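The oxane (tetrahydropyran) ring is numbered O1, C2 (quaternary), C3, C4, C5 (CHBr), C6 (CMe2) and is cut at two opposite bonds, C3–C4 and O1–C6. This leaves an O1–C2–C3 unit, a 2,2-disubstituted oxirane that already carries the bromine-bearing side chain, and a prenyl unit C4–C5–C6. The key step joins three components in one flask: a copper-catalysed prenyl Grignard opening of the oxirane makes C3–C4, and the resulting magnesium alkoxide is bromoetherified with NBS, closing O1–C6 and placing bromine on C5. It exploits the 3-bromo-2,2-dimethyl ether motif at C5/C6, the mark of a prenyl bromonium ion captured by the C2 oxygen. The precursor is an acyclic bromo epoxide made from (S)-linalool.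

Key step: step 6

Assumption: (S)-(+)-linalool is bought in enantiomerically enriched form and supplies the carbinol centre of the side chain; 3-methylbut-2-enylmagnesium chloride is bought as its THF solution.

Step 1
Reactants: 1 (S)-(+)-linalool
Product: 2 triethyl{[(3S)-3,7-dimethylocta-1,6-dien-3-yl]oxy}silane
Conditions: TESOTf, 2,6-lutidine, CH2Cl2, −78 → 0 °C
Reagents that add atoms: triethylsilyl trifluoromethanesulfonate (TESOTf), CC[Si](CC)(CC)OS(=O)(=O)C(F)(F)F
Why: Silyl triflate silylation of the hindered tertiary allylic alcohol, which should stop the carbinol oxygen from opening the later 6,7-epoxide (linalool-oxide-type cyclisation) and from being deprotonated by the Grignard reagent, with no stereocentre touched.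

Step 2
Reactants: 2 triethyl{[(3S)-3,7-dimethylocta-1,6-dien-3-yl]oxy}silane
Product: 3 (2E,6S)-2,6-dimethyl-6-[(triethylsilyl)oxy]octa-2,7-dien-1-ol
Conditions: SeO2 (cat.), t-BuOOH, salicylic acid (cat.), CH2Cl2, 0 °C → rt
Reagents that add atoms: selenium dioxide, O=[Se]=O (delivers the oxygen atom and is re-formed by the peroxide); tert-butyl hydroperoxide, CC(C)(C)OO
Why: Umbreit–Sharpless allylic oxidation (ene reaction, then [2,3]-sigmatropic shift of the allylseleninic acid) should hydroxylate the (E)-methyl group of the trisubstituted alkene selectively, the vinyl group having no allylic hydrogen.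

Step 3
Reactants: 3 (2E,6S)-2,6-dimethyl-6-[(triethylsilyl)oxy]octa-2,7-dien-1-ol
Product: 4 {(2S,3S)-2-methyl-3-[(3S)-3-methyl-3-[(triethylsilyl)oxy]pent-4-en-1-yl]oxiran-2-yl}methanol
Conditions: Ti(OiPr)4 (10 mol%), L-(+)-diethyl tartrate (12 mol%), t-BuOOH (decane solution), 4 Å molecular sieves, CH2Cl2, −20 °C
Reagents that add atoms: tert-butyl hydroperoxide, CC(C)(C)OO
Why: Katsuki–Sharpless asymmetric epoxidation, in which the L-(+)-tartrate titanium complex should deliver oxygen to the face of the (E)-2-methylallylic alcohol that gives the (2S,3S)-epoxide under reagent control, independent of the remote carbinol centre and leaving the vinyl silyl ether (not an allylic alcohol) alone.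

Step 4
Reactants: 4 {(2S,3S)-2-methyl-3-[(3S)-3-methyl-3-[(triethylsilyl)oxy]pent-4-en-1-yl]oxiran-2-yl}methanol
Product: 5 (2S,3R,6S)-3-bromo-2,6-dimethyl-6-[(triethylsilyl)oxy]oct-7-ene-1,2-diol
Conditions: Li2NiBr4 (THF solution), THF, 0 °C → rt; pH 7 phosphate buffer
Reagents that add atoms: dilithium tetrabromonickelate (Li2NiBr4), [Li+].[Li+].[Ni+2].[Br-].[Br-].[Br-].[Br-]
Why: Regioselective SN2 epoxide opening by soft nucleophilic bromide at C3 of the epoxy alcohol (the less substituted carbon, and the one remote from the electron-withdrawing hydroxymethyl group) with inversion, which should turn (3S) into the (3R)-bromide and leave the tertiary C–O bond, the later ring oxygen, untouched.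

Step 5
Reactants: 5 (2S,3R,6S)-3-bromo-2,6-dimethyl-6-[(triethylsilyl)oxy]oct-7-ene-1,2-diol
Product: 7 (2S)-2-{(1R,4S)-1-bromo-4-methyl-4-[(triethylsilyl)oxy]hex-5-en-1-yl}-2-methyloxirane, via primary triflate 6 (not isolated)
Conditions: Tf2O (1.05 equiv), 2,6-lutidine, CH2Cl2, −78 °C; then DBU, −78 → 0 °C
Reagents that add atoms: none
Why: Selective triflation of the primary hydroxyl followed by Williamson-type 3-exo-tet closure by the tertiary oxygen, where the triflate should leave orders of magnitude faster than the secondary bromide (a tosylate or mesylate would not outrun it), so the oxygen closes onto CH2 and the quaternary centre keeps its configuration because its C–O bond is not broken.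

Step 6
Reactants: 7 (2S)-2-{(1R,4S)-1-bromo-4-methyl-4-[(triethylsilyl)oxy]hex-5-en-1-yl}-2-methyloxirane; 8 3-methylbut-2-enylmagnesium chloride (prenylmagnesium chloride)
Product: 10 {[(3S,6R)-6-bromo-6-[(2S,5R)-5-bromo-2,6,6-trimethyloxan-2-yl]-3-methylhex-1-en-3-yl]oxy}triethylsilane, via chloromagnesium alkoxide 9 (not isolated)
Conditions: 8 (1.3 equiv), CuI (10 mol%), THF, −40 °C; then CH2Cl2, NBS (1.6 equiv), −78 → −20 °C, dark
Reagents that add atoms: N-bromosuccinimide (NBS), O=C1CCC(=O)N1Br
Why: Copper-catalysed SN2 opening of the oxirane at its unsubstituted CH2 carbon by the CH2 terminus of the prenyl group makes ring bond C3–C4 and the chloromagnesium alkoxide 9; NBS then turns the new trisubstituted alkene into a bromonium ion, which the alkoxide oxygen opens at the dimethyl-substituted carbon to make O1–C6 and, by anti addition, the C5–Br bond. The closest known reaction types are the copper-catalysed opening of epoxides by allylic Grignard reagents and the bromoetherification of 4-methylpent-3-enyl carbinols to 3-bromo-2,2-dimethyloxanes, run here in sequence as a three-component [3+3] annulation. The oxane ring closes in the 6-endo mode, preferred over 5-exo because the bromonium ion is opened at its tertiary carbon (Markovnikov). The only new stereocentre, C5, should be set by a chair-like transition state in which the branched CHBr side chain on C2 is equatorial, the C2 methyl takes the axial site beside the axial C6 methyl, and bromine ends up equatorial and trans to the side chain, which is (5R); C2 and the side-chain CHBr are carried through unchanged. The step needs the bromo alkoxide 9 not to close onto the neighbouring C–Br carbon, which the magnesium counter-ion and the low temperature should secure, since a magnesium halohydrinate is the resting form of an epoxide/magnesium halide pair. It also needs NBS to choose between two alkenes, and the trisubstituted alkene is far more nucleophilic than the vinyl group beside the silyloxy-bearing quaternary carbon.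

Step 7
Reactants: 10 {[(3S,6R)-6-bromo-6-[(2S,5R)-5-bromo-2,6,6-trimethyloxan-2-yl]-3-methylhex-1-en-3-yl]oxy}triethylsilane
Product: 11 (3S,6R)-6-bromo-6-[(2S,5R)-5-bromo-2,6,6-trimethyloxan-2-yl]-3-methylhex-1-en-3-ol
Conditions: HF·pyridine, pyridine, THF, 0 °C → rt
Reagents that add atoms: none
Why: Fluoride-driven cleavage of the Si–O bond (silyl ether deprotection) under buffered conditions that the two bromo ether units and the tertiary allylic alcohol should tolerate, with no stereocentre touched.

Compound list
1 | (S)-(+)-linalool, (3S)-3,7-dimethylocta-1,6-dien-3-ol | C=C[C@@](C)(O)CCC=C(C)C | starting material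
2 | triethyl{[(3S)-3,7-dimethylocta-1,6-dien-3-yl]oxy}silane | C=C[C@@](C)(O[Si](CC)(CC)CC)CCC=C(C)C | intermediate
3 | (2E,6S)-2,6-dimethyl-6-[(triethylsilyl)oxy]octa-2,7-dien-1-ol | C=C[C@@](C)(O[Si](CC)(CC)CC)CC/C=C(\C)CO | intermediate
4 | {(2S,3S)-2-methyl-3-[(3S)-3-methyl-3-[(triethylsilyl)oxy]pent-4-en-1-yl]oxiran-2-yl}methanol | C=C[C@@](C)(O[Si](CC)(CC)CC)CC[C@@H]1O[C@@]1(C)CO | intermediate
5 | (2S,3R,6S)-3-bromo-2,6-dimethyl-6-[(triethylsilyl)oxy]oct-7-ene-1,2-diol | C=C[C@@](C)(O[Si](CC)(CC)CC)CC[C@@H](Br)[C@@](C)(O)CO | intermediate
6 | (2S,3R,6S)-3-bromo-2-hydroxy-2,6-dimethyl-6-[(triethylsilyl)oxy]oct-7-en-1-yl trifluoromethanesulfonate | C=C[C@@](C)(O[Si](CC)(CC)CC)CC[C@@H](Br)[C@@](C)(O)COS(=O)(=O)C(F)(F)F | intermediate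
7 | (2S)-2-{(1R,4S)-1-bromo-4-methyl-4-[(triethylsilyl)oxy]hex-5-en-1-yl}-2-methyloxirane | C=C[C@@](C)(O[Si](CC)(CC)CC)CC[C@@H](Br)[C@]1(C)CO1 | intermediate
8 | 3-methylbut-2-enylmagnesium chloride (prenylmagnesium chloride) | CC(C)=CC[Mg]Cl | starting material
9 | chloromagnesium (3S,6R,7S)-6-bromo-3,7,11-trimethyl-3-[(triethylsilyl)oxy]dodeca-1,10-dien-7-olate | C=C[C@@](C)(O[Si](CC)(CC)CC)CC[C@@H](Br)[C@@](C)(O[Mg]Cl)CCC=C(C)C | intermediate
10 | {[(3S,6R)-6-bromo-6-[(2S,5R)-5-bromo-2,6,6-trimethyloxan-2-yl]-3-methylhex-1-en-3-yl]oxy}triethylsilane | C=C[C@@](C)(O[Si](CC)(CC)CC)CC[C@@H](Br)[C@]1(C)CC[C@@H](Br)C(C)(C)O1 | intermediate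
11 | (3S,6R)-6-bromo-6-[(2S,5R)-5-bromo-2,6,6-trimethyloxan-2-yl]-3-methylhex-1-en-3-ol | C=C[C@@](C)(O)CC[C@@H](Br)[C@]1(C)CC[C@@H](Br)C(C)(C)O1 | target

Total step count: 7. Longest linear sequence: 7 steps (1 to 11).

Steps most likely to fail

Step 6 (key step). Three processes may go wrong: transfer of the prenyl group through its substituted terminus (reverse prenylation), closure of the bromo alkoxide back onto the bromide-bearing carbon before the bromonium ion is formed, and 5-exo instead of 6-endo ring closure or poor facial selectivity in the one-pot medium. The fallback sets out from 7 and comes back at 10, with the carbon–carbon bond and the ring closure made in separate, individually optimised steps. Compound 7 would be opened with allylmagnesium bromide and catalytic CuI in THF at −40 °C, an allyl group having no regiochemical ambiguity, and quenched cold with aqueous NH4Cl to give the bromohydrin (3S,6R,7S)-6-bromo-3,7-dimethyl-3-[(triethylsilyl)oxy]undeca-1,10-dien-7-ol F1. Cross-metathesis of its unhindered terminal alkene in 2-methyl-2-butene with the second-generation Grubbs catalyst should give (3S,6R,7S)-6-bromo-3,7,11-trimethyl-3-[(triethylsilyl)oxy]dodeca-1,10-dien-7-ol F2; the hindered vinyl group beside the silyloxy carbon should not take part. F2 would then be cyclised with 2,4,4,6-tetrabromocyclohexa-2,5-dienone in nitromethane at 0 °C (or NBS in hexafluoroisopropanol), conditions made for 6-endo bromoetherification of free tertiary alcohols, to give 10.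

Step 5. The tertiary oxygen may displace the neighbouring secondary bromide instead of the triflate (return to a 6,7-epoxide), the tertiary hydroxyl may be triflated, or the hydroxy triflate may undergo a semipinacol shift before it closes. The fallback sets out from 5 and comes back at 7 and makes no new compound (F0). It is a Mitsunobu cyclodehydration (PPh3, diisopropyl azodicarboxylate, toluene, 0 °C → rt), which activates only the primary hydroxyl as an alkoxyphosphonium inside a betaine. No sulfonate ester and no external base are involved, and ring closure by the tertiary oxygen again keeps the quaternary centre.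

Step 2. Over-oxidation to the enal, incomplete conversion, competing oxidation of the allylic methylene group and loss of the silyl ether to acidic selenium species may each cut the supply of 3. The fallback sets out from 2 and comes back at 3 and builds the (E)-allylic alcohol by olefination instead of C–H oxidation. Ozone, dosed to one equivalent in CH2Cl2/MeOH at −78 °C and followed by Me2S, should cleave only the electron-rich trisubstituted alkene and give (4S)-4-methyl-4-[(triethylsilyl)oxy]hex-5-enal F3. A Wittig reaction with ethyl 2-(triphenylphosphoranylidene)propanoate in CH2Cl2 should give ethyl (2E,6S)-2,6-dimethyl-6-[(triethylsilyl)oxy]octa-2,7-dienoate F4, and DIBAL-H in CH2Cl2 at −78 °C reduces F4 to 3.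

Further compounds
F1 | step 6 | (3S,6R,7S)-6-bromo-3,7-dimethyl-3-[(triethylsilyl)oxy]undeca-1,10-dien-7-ol | C=C[C@@](C)(O[Si](CC)(CC)CC)CC[C@@H](Br)[C@@](C)(O)CCC=C
F2 | step 6 | (3S,6R,7S)-6-bromo-3,7,11-trimethyl-3-[(triethylsilyl)oxy]dodeca-1,10-dien-7-ol | C=C[C@@](C)(O[Si](CC)(CC)CC)CC[C@@H](Br)[C@@](C)(O)CCC=C(C)C
F0 | step 5 | none | none
F3 | step 2 | (4S)-4-methyl-4-[(triethylsilyl)oxy]hex-5-enal | C=C[C@@](C)(O[Si](CC)(CC)CC)CCC=O
F4 | step 2 | ethyl (2E,6S)-2,6-dimethyl-6-[(triethylsilyl)oxy]octa-2,7-dienoate | C=C[C@@](C)(O[Si](CC)(CC)CC)CC/C=C(\C)C(=O)OCC
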